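**Retrosynthetic overview**
1. The target comes from a bis-TIPS ether by desilylation; the C7 1,1-dimethylallyl group is installed last by aromatic Claisen rearrangement of a 6-O-prenyl ether of the 2-arylbenzofuran (para position C3a blocked, C5 shielded by a 4-OTIPS group).
2. The benzofuran (second ring formed) comes from acid cyclodehydration of a 2,6-dihydroxybenzyl aryl ketone whose two ortho oxygens are equivalent, so only one benzofuran can form.
3. The ketone comes from Krapcho decarboxylation of a β-keto ester, made in the key step: an intermolecular crossed Claisen condensation of a methyl arylacetate enolate with a chroman-5-carbonyl imidazolide.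
4. The arylacetate comes from phloroglucinol (bis-MOM, benzyl, ortho-lithiation/oxirane, oxidation, esterification).
5. The chroman acid (first ring formed) comes from methyl 3,5-dimethoxybenzoate (iodination, Mg/Cu prenylation, demethylation with chroman closure, MOM, saponification).

Assumption: the target has no stereocentre and no stereogenic double bond, so it is achiral and needs no stereocontrol; the transient stereocentres in 19, 22 and 27 are racemic and are erased in the same or the next step.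

**Route**

Step 1
Reactants: 1 methyl 3,5-dimethoxybenzoate
Product: 2 methyl 2-iodo-3,5-dimethoxybenzoate
Conditions: NIS (1.05 equiv), TFA (0.3 equiv), MeCN, rt, dark
Reagents that add atoms: N-iodosuccinimide, O=C1CCC(=O)N1I
Why: Electrophilic aromatic iodination goes to C2 (para to one OMe, ortho to the other) because C4 is squeezed between two OMe groups.

Step 2
Reactants: 2 methyl 2-iodo-3,5-dimethoxybenzoate
Product: 4 methyl 3,5-dimethoxy-2-(3-methylbut-2-en-1-yl)benzoate, via aryl Grignard reagent 3 (not isolated)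
Conditions: i-PrMgCl·LiCl (1.1 equiv), THF, −40 °C, 45 min; CuBr·SMe2 (10 mol%), prenyl bromide (1.5 equiv), −40 → 0 °C
Reagents that add atoms: 1-bromo-3-methylbut-2-ene (prenyl bromide), CC(C)=CCBr
Why: Iodine–magnesium exchange at −40 °C outruns attack on the ester, and the copper-catalysed allylic substitution puts the di-ortho-substituted aryl group on the unhindered primary carbon of prenyl bromide (SN2) instead of the tertiary γ-carbon.

Step 3
Reactants: 4 methyl 3,5-dimethoxy-2-(3-methylbut-2-en-1-yl)benzoate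
Product: 6 methyl 7-hydroxy-2,2-dimethylchromane-5-carboxylate, via methyl 3,5-dihydroxy-2-prenylbenzoate 5 (not isolated)
Conditions: BBr3 (4 equiv), CH2Cl2, −78 → 0 °C; then MeOH, 65 °C, 2 h
Reagents that add atoms: none
Why: BBr3 demethylates both aryl ethers (the benzoate survives at ≤0 °C), and the methanolic HBr formed on quenching protonates the prenyl alkene at the Markovnikov position so that the only ortho hydroxyl closes the 2,2-dimethylchroman ring (acid-catalysed hydroalkoxylation), the other OH being para and out of reach.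

Step 4
Reactants: 6 methyl 7-hydroxy-2,2-dimethylchromane-5-carboxylate
Product: 7 methyl 7-(methoxymethoxy)-2,2-dimethylchromane-5-carboxylate
Conditions: MOMCl (1.5 equiv), i-Pr2NEt (2 equiv), CH2Cl2, 0 °C → rt
Reagents that add atoms: chloromethyl methyl ether, COCCl
Why: O-alkylation of the single phenol gives a base-stable acetal that survives saponification, the enolate step and Krapcho conditions.

Step 5
Reactants: 7 methyl 7-(methoxymethoxy)-2,2-dimethylchromane-5-carboxylate
Product: 8 7-(methoxymethoxy)-2,2-dimethylchromane-5-carboxylic acid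
Conditions: LiOH·H2O (5 equiv), THF/MeOH/H2O, 60 °C; then 1 M HCl to pH 4, 0 °C
Reagents that add atoms: lithium hydroxide (carboxyl OH oxygen), [Li+].[OH-]
Why: Ester saponification (BAc2) leaves the MOM ether and the chroman untouched, and brief cold acidification to pH 4 does not cleave the acetal.

Step 6
Reactants: 9 phloroglucinol
Product: 10 3,5-bis(methoxymethoxy)phenol
Conditions: MOMCl (2.0 equiv), i-Pr2NEt (2.2 equiv), DMF, 0 °C → rt; chromatography
Reagents that add atoms: chloromethyl methyl ether, COCCl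
Why: Statistical O-alkylation of a cheap symmetric triol with a hard electrophile (no C-alkylation) gives the bis-ether in about 40%, separable from mono- and tris-ether.

Step 7
Reactants: 10 3,5-bis(methoxymethoxy)phenol
Product: 11 1-(benzyloxy)-3,5-bis(methoxymethoxy)benzene
Conditions: BnBr (1.2 equiv), K2CO3 (2 equiv), DMF, rt
Reagents that add atoms: benzyl bromide, BrCc1ccccc1
Why: Williamson etherification marks the future benzofuran 6-oxygen with a group that is stable to BuLi, enolates and acid and is removed later by hydrogenolysis.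

Step 8
Reactants: 11 1-(benzyloxy)-3,5-bis(methoxymethoxy)benzene
Product: 13 2-[4-(benzyloxy)-2,6-bis(methoxymethoxy)phenyl]ethan-1-ol, via aryllithium 12 (not isolated)
Conditions: n-BuLi (1.2 equiv), THF, 0 °C, 1 h; oxirane (3 equiv, THF solution), 0 °C → rt; H2O
Reagents that add atoms: oxirane (ethylene oxide), C1CO1
Why: Directed ortho-metalation occurs at the carbon flanked by the two cooperating OMOM groups, and the aryllithium opens the epoxide to give the two-carbon side chain.

Step 9
Reactants: 13 2-[4-(benzyloxy)-2,6-bis(methoxymethoxy)phenyl]ethan-1-ol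
Product: 15 2-[4-(benzyloxy)-2,6-bis(methoxymethoxy)phenyl]acetic acid, via arylacetaldehyde 14 (not isolated)
Conditions: TEMPO (0.2 equiv), PhI(OAc)2 (2.5 equiv), MeCN/H2O 1:1, rt
Reagents that add atoms: water, O
Why: Oxoammonium (TEMPO/BAIB) oxidation takes the primary alcohol through the aldehyde hydrate to the acid under near-neutral conditions that spare the acetals and the benzyl ether.

Step 10
Reactants: 15 2-[4-(benzyloxy)-2,6-bis(methoxymethoxy)phenyl]acetic acid
Product: 16 methyl 2-[4-(benzyloxy)-2,6-bis(methoxymethoxy)phenyl]acetate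
Conditions: MeI (1.5 equiv), K2CO3 (2 equiv), DMF, rt
Reagents that add atoms: iodomethane, CI
Why: Carboxylate SN2 alkylation gives the methyl ester needed for clean enolate formation and later Krapcho cleavage.

Step 11 (key step)
Reactants: 8 7-(methoxymethoxy)-2,2-dimethylchromane-5-carboxylic acid; 16 methyl 2-[4-(benzyloxy)-2,6-bis(methoxymethoxy)phenyl]acetate
Product: 19 methyl 2-[4-(benzyloxy)-2,6-bis(methoxymethoxy)phenyl]-3-[7-(methoxymethoxy)-2,2-dimethylchroman-5-yl]-3-oxopropanoate, via acyl imidazolide 17 (not isolated), via lithium enolate 18 (not isolated)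
Conditions: 8, CDI (1.1 equiv), THF, rt, 1 h; separately 16, LiHMDS (3.2 equiv), THF, −78 °C; add the imidazolide solution, −78 → 0 °C; AcOH quench
Reagents that add atoms: none
Why: Crossed Claisen condensation: the ester enolate is C-acylated by the neutral, MOM-compatible acyl imidazolide, and the extra base takes up the free imidazole and deprotonates the β-keto ester to drive the reaction (the new α-stereocentre is racemic and is removed in step 12).

Step 12
Reactants: 19 the β-keto ester
Product: 20 2-[4-(benzyloxy)-2,6-bis(methoxymethoxy)phenyl]-1-[7-(methoxymethoxy)-2,2-dimethylchroman-5-yl]ethan-1-one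
Conditions: LiCl (3 equiv), H2O (3 equiv), DMSO, 140 °C
Reagents that add atoms: none
Why: Krapcho dealkoxycarbonylation removes the ester under neutral conditions, so no ortho phenol is freed before the carboxyl is gone (this avoids a benzofuran-3-carboxylate).

Step 13
Reactants: 20 the ketone
Product: 23 6-(benzyloxy)-2-(7-hydroxy-2,2-dimethylchroman-5-yl)-1-benzofuran-4-ol, via triol ketone 21 (not isolated), via hemiketal 22 (not isolated)
Conditions: 3 M HCl, MeOH/THF, 50 °C, 4 h
Reagents that add atoms: none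
Why: Acetal methanolysis frees the phenols and the 2-hydroxybenzyl ketone cyclodehydrates through its hemiketal to the aromatic furan; the two ortho hydroxyls are equivalent, so only one benzofuran forms and the benzyl ether stays at O6.

Step 14
Reactants: 23 6-(benzyloxy)-2-(7-hydroxy-2,2-dimethylchroman-5-yl)-1-benzofuran-4-ol
Product: 24 6-(benzyloxy)-4-[(triisopropylsilyl)oxy]-2-{2,2-dimethyl-7-[(triisopropylsilyl)oxy]chroman-5-yl}-1-benzofuran
Conditions: TIPSCl (3 equiv), imidazole (6 equiv), DMF, 40 °C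
Reagents that add atoms: chlorotri(propan-2-yl)silane, CC(C)[Si](Cl)(C(C)C)C(C)C
Why: Silylation of both free phenols gives thermally stable, fluoride-labile ethers, and the bulky 4-OTIPS group later shields C5.

Step 15
Reactants: 24 the bis-TIPS benzyl ether
Product: 25 4-[(triisopropylsilyl)oxy]-2-{2,2-dimethyl-7-[(triisopropylsilyl)oxy]chroman-5-yl}-1-benzofuran-6-ol
Conditions: H2 (1 atm), 10% Pd/C, EtOAc/EtOH, rt
Reagents that add atoms: none
Why: Hydrogenolysis cleaves the benzyl ether before any alkene is present, and the 2-arylbenzofuran and silyl ethers are inert at 1 atm and rt.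

Step 16
Reactants: 25 the 6-hydroxybenzofuran
Product: 26 6-[(3-methylbut-2-en-1-yl)oxy]-4-[(triisopropylsilyl)oxy]-2-{2,2-dimethyl-7-[(triisopropylsilyl)oxy]chroman-5-yl}-1-benzofuran
Conditions: 3-methylbut-2-en-1-ol (1.5 equiv), PPh3 (1.5 equiv), DIAD (1.5 equiv), THF, 0 °C → rt
Reagents that add atoms: 3-methylbut-2-en-1-ol (prenol), CC(C)=CCO
Why: Mitsunobu etherification prenylates the unhindered phenol under neutral conditions, so the base-sensitive aryl silyl ethers are not disturbed.

Step 17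
Reactants: 26 the 6-O-prenyl ether
Product: 28 7-(2-methylbut-3-en-2-yl)-4-[(triisopropylsilyl)oxy]-2-{2,2-dimethyl-7-[(triisopropylsilyl)oxy]chroman-5-yl}-1-benzofuran-6-ol, via cyclohexadienone 27 (not isolated)
Conditions: PhNEt2, 190 °C, 2 h, Ar, sealed tube
Reagents that add atoms: none
Why: Aromatic Claisen rearrangement ([3,3] with allyl inversion, then tautomerisation, no by-product) can only end at an ortho carbon because the para position is the ring fusion, and C7 should be favoured over C5 by the higher C6–C7 bond order of benzofuran and by the 4-OTIPS group flanking C5.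

Step 18
Reactants: 28 the bis-TIPS ether
Product: 29 2-(7-hydroxy-2,2-dimethylchroman-5-yl)-7-(2-methylbut-3-en-2-yl)-1-benzofuran-4,6-diol (target)
Conditions: TBAF (2.4 equiv), AcOH (2.4 equiv), THF, 0 °C → rt
Reagents that add atoms: none
Why: Fluoride desilylation under acetic acid buffering frees both phenols without acid, so the 1,1-dimethylallyl group next to the phenol cannot cyclise.

**Compound list**
1 | methyl 3,5-dimethoxybenzoate | COC(=O)c1cc(OC)cc(OC)c1 | starting material
2 | methyl 2-iodo-3,5-dimethoxybenzoate | COC(=O)c1cc(OC)cc(OC)c1I | intermediate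
3 | [2-(methoxycarbonyl)-4,6-dimethoxyphenyl]magnesium chloride (formed in situ) | COC(=O)c1cc(OC)cc(OC)c1[Mg]Cl | intermediate
4 | methyl 3,5-dimethoxy-2-(3-methylbut-2-en-1-yl)benzoate | COC(=O)c1cc(OC)cc(OC)c1CC=C(C)C | intermediate
5 | methyl 3,5-dihydroxy-2-(3-methylbut-2-en-1-yl)benzoate (formed in situ) | COC(=O)c1cc(O)cc(O)c1CC=C(C)C | intermediate
6 | methyl 7-hydroxy-2,2-dimethylchromane-5-carboxylate | COC(=O)c1cc(O)cc2OC(C)(C)CCc12 | intermediate
7 | methyl 7-(methoxymethoxy)-2,2-dimethylchromane-5-carboxylate | COC(=O)c1cc(OCOC)cc2OC(C)(C)CCc12 | intermediate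
8 | 7-(methoxymethoxy)-2,2-dimethylchromane-5-carboxylic acid | OC(=O)c1cc(OCOC)cc2OC(C)(C)CCc12 | intermediate
9 | phloroglucinol (benzene-1,3,5-triol) | Oc1cc(O)cc(O)c1 | starting material
10 | 3,5-bis(methoxymethoxy)phenol | COCOc1cc(O)cc(OCOC)c1 | intermediate
11 | 1-(benzyloxy)-3,5-bis(methoxymethoxy)benzene | COCOc1cc(OCOC)cc(OCc2ccccc2)c1 | intermediate
12 | [4-(benzyloxy)-2,6-bis(methoxymethoxy)phenyl]lithium (formed in situ) | [Li]c1c(OCOC)cc(OCc2ccccc2)cc1OCOC | intermediate
13 | 2-[4-(benzyloxy)-2,6-bis(methoxymethoxy)phenyl]ethan-1-ol | OCCc1c(OCOC)cc(OCc2ccccc2)cc1OCOC | intermediate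
14 | 2-[4-(benzyloxy)-2,6-bis(methoxymethoxy)phenyl]acetaldehyde (formed in situ) | O=CCc1c(OCOC)cc(OCc2ccccc2)cc1OCOC | intermediate
15 | 2-[4-(benzyloxy)-2,6-bis(methoxymethoxy)phenyl]acetic acid | OC(=O)Cc1c(OCOC)cc(OCc2ccccc2)cc1OCOC | intermediate
16 | methyl 2-[4-(benzyloxy)-2,6-bis(methoxymethoxy)phenyl]acetate | COC(=O)Cc1c(OCOC)cc(OCc2ccccc2)cc1OCOC | intermediate
17 | (1H-imidazol-1-yl)[7-(methoxymethoxy)-2,2-dimethylchroman-5-yl]methanone (formed in situ) | O=C(n1ccnc1)c1cc(OCOC)cc2OC(C)(C)CCc12 | intermediate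
18 | lithium enolate of 16 (formed in situ) | COC(O[Li])=Cc1c(OCOC)cc(OCc2ccccc2)cc1OCOC | intermediate
19 | methyl 2-[4-(benzyloxy)-2,6-bis(methoxymethoxy)phenyl]-3-[7-(methoxymethoxy)-2,2-dimethylchroman-5-yl]-3-oxopropanoate (racemic) | COC(=O)C(C(=O)c1cc(OCOC)cc2OC(C)(C)CCc12)c1c(OCOC)cc(OCc2ccccc2)cc1OCOC | intermediate
20 | 2-[4-(benzyloxy)-2,6-bis(methoxymethoxy)phenyl]-1-[7-(methoxymethoxy)-2,2-dimethylchroman-5-yl]ethan-1-one | O=C(Cc1c(OCOC)cc(OCc2ccccc2)cc1OCOC)c1cc(OCOC)cc2OC(C)(C)CCc12 | intermediate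
21 | 2-[4-(benzyloxy)-2,6-dihydroxyphenyl]-1-(7-hydroxy-2,2-dimethylchroman-5-yl)ethan-1-one (formed in situ) | O=C(Cc1c(O)cc(OCc2ccccc2)cc1O)c1cc(O)cc2OC(C)(C)CCc12 | intermediate
22 | 6-(benzyloxy)-2-(7-hydroxy-2,2-dimethylchroman-5-yl)-2,3-dihydro-1-benzofuran-2,4-diol (racemic, formed in situ) | OC1(c2cc(O)cc3OC(C)(C)CCc23)Cc2c(O)cc(OCc3ccccc3)cc2O1 | intermediate
23 | 6-(benzyloxy)-2-(7-hydroxy-2,2-dimethylchroman-5-yl)-1-benzofuran-4-ol | Oc1cc(OCc2ccccc2)cc2oc(-c3cc(O)cc4OC(C)(C)CCc34)cc12 | intermediate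
24 | 6-(benzyloxy)-4-[(triisopropylsilyl)oxy]-2-{2,2-dimethyl-7-[(triisopropylsilyl)oxy]chroman-5-yl}-1-benzofuran | CC(C)[Si](C(C)C)(C(C)C)Oc1cc(OCc2ccccc2)cc2oc(-c3cc(O[Si](C(C)C)(C(C)C)C(C)C)cc4OC(C)(C)CCc34)cc12 | intermediate
25 | 4-[(triisopropylsilyl)oxy]-2-{2,2-dimethyl-7-[(triisopropylsilyl)oxy]chroman-5-yl}-1-benzofuran-6-ol | CC(C)[Si](C(C)C)(C(C)C)Oc1cc(O)cc2oc(-c3cc(O[Si](C(C)C)(C(C)C)C(C)C)cc4OC(C)(C)CCc34)cc12 | intermediate
26 | 6-[(3-methylbut-2-en-1-yl)oxy]-4-[(triisopropylsilyl)oxy]-2-{2,2-dimethyl-7-[(triisopropylsilyl)oxy]chroman-5-yl}-1-benzofuran | CC(C)=CCOc1cc(O[Si](C(C)C)(C(C)C)C(C)C)c2cc(-c3cc(O[Si](C(C)C)(C(C)C)C(C)C)cc4OC(C)(C)CCc34)oc2c1 | intermediate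
27 | 7-(2-methylbut-3-en-2-yl)-4-[(triisopropylsilyl)oxy]-2-{2,2-dimethyl-7-[(triisopropylsilyl)oxy]chroman-5-yl}-1-benzofuran-6(7H)-one (racemic, formed in situ) | C=CC(C)(C)C1C(=O)C=C(O[Si](C(C)C)(C(C)C)C(C)C)c2cc(-c3cc(O[Si](C(C)C)(C(C)C)C(C)C)cc4OC(C)(C)CCc34)oc12 | intermediate
28 | 7-(2-methylbut-3-en-2-yl)-4-[(triisopropylsilyl)oxy]-2-{2,2-dimethyl-7-[(triisopropylsilyl)oxy]chroman-5-yl}-1-benzofuran-6-ol | C=CC(C)(C)c1c(O)cc(O[Si](C(C)C)(C(C)C)C(C)C)c2cc(-c3cc(O[Si](C(C)C)(C(C)C)C(C)C)cc4OC(C)(C)CCc34)oc12 | intermediate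
29 | 2-(7-hydroxy-2,2-dimethylchroman-5-yl)-7-(2-methylbut-3-en-2-yl)-1-benzofuran-4,6-diol | C=CC(C)(C)c1c(O)cc(O)c2cc(-c3cc(O)cc4c3CCC(C)(C)O4)oc12 | target

**Totals and risks**
Total step count: 18. Longest linear sequence: 13 steps (steps 1–5 then 11–18, or equally steps 6–10 then 11–18).

Most likely to fail, in order:

Step 17 (regiochemistry C7 versus C5 and thermal side reactions of the o-(1,1-dimethylallyl)phenol). The fallback replaces the sigmatropic shift by directed metalation and sets out from 25. Capping with MOMCl/i-Pr2NEt gives 6-(methoxymethoxy)-4-[(triisopropylsilyl)oxy]-2-{2,2-dimethyl-7-[(triisopropylsilyl)oxy]chroman-5-yl}-1-benzofuran F6. Lithiation with n-BuLi/TMEDA (THF, −40 → 0 °C) should occur at C7, the only C–H between the OMOM group and the furan oxygen (C5 is flanked by the non-directing OTIPS), and iodine then gives 7-iodo-6-(methoxymethoxy)-4-[(triisopropylsilyl)oxy]-2-{2,2-dimethyl-7-[(triisopropylsilyl)oxy]chroman-5-yl}-1-benzofuran F7. A γ-selective Suzuki–Miyaura coupling with 3-methylbut-2-enylboronic acid pinacol ester (Pd precatalyst with a γ-directing biaryl phosphine, K3PO4, THF/H2O) gives 6-(methoxymethoxy)-7-(2-methylbut-3-en-2-yl)-4-[(triisopropylsilyl)oxy]-2-{2,2-dimethyl-7-[(triisopropylsilyl)oxy]chroman-5-yl}-1-benzofuran F8. This coupling is itself uncertain at a di-ortho-substituted carbon. Brief 2 M HCl in MeOH/THF at rt removes the MOM group and the route is rejoined at 28.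

Step 11 (C-acylation between a di-ortho-substituted enolate and an ortho-substituted acyl donor may be slow). The fallback uses an aldol addition to a smaller, more electrophilic aldehyde followed by oxidation; it sets out from 7 and 16. LiAlH4 (THF, 0 °C) reduces 7 to [7-(methoxymethoxy)-2,2-dimethylchroman-5-yl]methanol F3, and MnO2 (CH2Cl2) oxidises it to 7-(methoxymethoxy)-2,2-dimethylchromane-5-carbaldehyde F4. The lithium enolate 18 (from 16 with LDA, THF, −78 °C) adds to F4 and a cold quench gives methyl 2-[4-(benzyloxy)-2,6-bis(methoxymethoxy)phenyl]-3-hydroxy-3-[7-(methoxymethoxy)-2,2-dimethylchroman-5-yl]propanoate F5 as a diastereomer mixture. Dess–Martin periodinane (NaHCO3, CH2Cl2) oxidises F5 and the route is rejoined at 19.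

Step 2 (functionalised Grignard next to an ester; possible SN2′ or homocoupling). The fallback builds the side chain by a Heck reaction; it sets out from 2. Coupling with 2-methylbut-3-en-2-ol (Pd(OAc)2, n-Bu4NCl, NaHCO3, DMF, 80 °C) gives methyl 2-[(E)-3-hydroxy-3-methylbut-1-en-1-yl]-3,5-dimethoxybenzoate F1. Hydrogenation (H2, Pd/C, EtOAc) gives methyl 2-(3-hydroxy-3-methylbutyl)-3,5-dimethoxybenzoate F2. BBr3 (CH2Cl2, −78 → 0 °C) followed by hot methanol demethylates F2 and closes the chroman through the tertiary cation, and the route is rejoined at 6.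

**Further compounds**
F1 | step 2 | methyl 2-[(E)-3-hydroxy-3-methylbut-1-en-1-yl]-3,5-dimethoxybenzoate | COC(=O)c1cc(OC)cc(OC)c1/C=C/C(C)(C)O
F2 | step 2 | methyl 2-(3-hydroxy-3-methylbutyl)-3,5-dimethoxybenzoate | COC(=O)c1cc(OC)cc(OC)c1CCC(C)(C)O
F3 | step 11 | [7-(methoxymethoxy)-2,2-dimethylchroman-5-yl]methanol | OCc1cc(OCOC)cc2OC(C)(C)CCc12
F4 | step 11 | 7-(methoxymethoxy)-2,2-dimethylchromane-5-carbaldehyde | O=Cc1cc(OCOC)cc2OC(C)(C)CCc12
F5 | step 11 | methyl 2-[4-(benzyloxy)-2,6-bis(methoxymethoxy)phenyl]-3-hydroxy-3-[7-(methoxymethoxy)-2,2-dimethylchroman-5-yl]propanoate (racemic diastereomer mixture) | COC(=O)C(C(O)c1cc(OCOC)cc2OC(C)(C)CCc12)c1c(OCOC)cc(OCc2ccccc2)cc1OCOC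
F6 | step 17 | 6-(methoxymethoxy)-4-[(triisopropylsilyl)oxy]-2-{2,2-dimethyl-7-[(triisopropylsilyl)oxy]chroman-5-yl}-1-benzofuran | COCOc1cc(O[Si](C(C)C)(C(C)C)C(C)C)c2cc(-c3cc(O[Si](C(C)C)(C(C)C)C(C)C)cc4OC(C)(C)CCc34)oc2c1
F7 | step 17 | 7-iodo-6-(methoxymethoxy)-4-[(triisopropylsilyl)oxy]-2-{2,2-dimethyl-7-[(triisopropylsilyl)oxy]chroman-5-yl}-1-benzofuran | COCOc1cc(O[Si](C(C)C)(C(C)C)C(C)C)c2cc(-c3cc(O[Si](C(C)C)(C(C)C)C(C)C)cc4OC(C)(C)CCc34)oc2c1I
F8 | step 17 | 6-(methoxymethoxy)-7-(2-methylbut-3-en-2-yl)-4-[(triisopropylsilyl)oxy]-2-{2,2-dimethyl-7-[(triisopropylsilyl)oxy]chroman-5-yl}-1-benzofuran | C=CC(C)(C)c1c(OCOC)cc(O[Si](C(C)C)(C(C)C)C(C)C)c2cc(-c3cc(O[Si](C(C)C)(C(C)C)C(C)C)cc4OC(C)(C)CCc34)oc12
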